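Side-chain carbons are numbered C1'–C17' from the resorcinol ring. Everything rests on cutting the C4'–C5' bond, a methylene–methylene link in the middle of the heptamethylene tether between ring carbon C5 and the C8'=C9' Z-olefin, remote from any polarising group. One operation makes it: 9-BBN turns the terminal olefin of a 5-(but-3-enyl)resorcinol dibenzyl ether into a C4' nucleophile, which Pd/PCy3 couples with the C5' primary bromide of (3S,9Z)-13-bromotridec-9-en-3-ol, a fragment that already holds the Z-olefin and the (S)-carbinol. The step exploits that C5' is primary and three bonds from C8': oxidative addition is easy, olefin insertion is not, and 9-BBN never meets that olefin.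

Key step: step 4

Assumption: compounds 1, 2, 4, 5 and 8, 9-BBN and the cyclometalated ruthenium nitrato metathesis catalyst are taken as purchased.

Step 1
Reactants: 1 3,5-bis(benzyloxy)benzyl bromide; 2 allylmagnesium bromide
Product: 3 1,3-bis(benzyloxy)-5-(but-3-en-1-yl)benzene
Conditions: 2 (1.0 M in Et2O, 1.3 equiv), THF, 0 °C → rt; aq. NH4Cl
Reagents that add atoms: none
Why: SN2-type allyl–benzyl coupling of an allyl Grignard reagent with a benzylic bromide is fast without a catalyst and leaves the aryl benzyl ethers untouched.

Step 2
Reactants: 4 6-bromohex-1-ene; 5 (S)-1,2-epoxybutane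
Product: 7 (S)-dec-9-en-3-ol, via hex-5-enylmagnesium bromide 6 (not isolated)
Conditions: Mg, THF, 20 °C; then CuI (10 mol%), 5, THF, −40 → 0 °C; aq. NH4Cl
Reagents that add atoms: none
Why: Copper-catalysed Grignard opening of a terminal epoxide is an SN2 attack at the unsubstituted CH2, so the C–O stereocentre of 5 is not touched and appears as the (S)-carbinol (the former ring CH2 still outranks ethyl, so the descriptor stays S); any cyclopentylmethyl Grignard formed by radical 5-exo closure during magnesium insertion gives an olefin-free alcohol that cannot enter step 3 and is removed there.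

Step 3
Reactants: 7 (S)-dec-9-en-3-ol; 8 5-bromopent-1-ene
Product: 9 (3S,9Z)-13-bromotridec-9-en-3-ol
Conditions: cyclometalated N-adamantyl NHC Ru nitrato alkylidene (Z-selective metathesis catalyst, 3 mol%), 8 (4 equiv), THF, 35 °C, static vacuum
Reagents that add atoms: none
Why: Z-selective olefin cross-metathesis: the chelating N-adamantyl NHC forces both substituents of the ruthenacyclobutane to the side away from the N-aryl group so that the kinetic Z-olefin is released, the excess of cheap 8 channels 7 into the cross product, ruthenium tolerates the free hydroxyl and the primary bromide, and the three possible metathesis products carry zero, one or two hydroxyl groups and should separate on silica.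

Step 4
Reactants: 3 1,3-bis(benzyloxy)-5-(but-3-en-1-yl)benzene; 9 (3S,9Z)-13-bromotridec-9-en-3-ol
Product: 11 (3S,9Z)-17-[3,5-bis(benzyloxy)phenyl]heptadec-9-en-3-ol, via B-alkyl-9-BBN borane 10 (not isolated)
Conditions: 3 (1.6 equiv), 9-BBN (1.5 equiv), THF, 0 °C → rt; then 9 (1.0 equiv), Pd(OAc)2 (4 mol%), PCy3 (8 mol%), K3PO4·H2O (1.3 equiv), THF, rt
Reagents that add atoms: none
Why: 9-BBN adds anti-Markovnikov to the only olefin of 3 to give the primary alkylborane 10, which after quaternisation by hydroxide/phosphate transmetalates to the alkylpalladium(II) bromide formed by SN2-type oxidative addition of Pd(0)/PCy3 into the C5'–Br bond of 9, and reductive elimination then forms the C4'–C5' bond. The closest known reaction type is the Pd/PCy3-catalysed Suzuki–Miyaura coupling of B-alkyl-9-BBN reagents with unactivated primary alkyl bromides that carry β-hydrogens. No ring is closed and no stereocentre is formed; the (S)-carbinol and the Z-olefin are spectators. The step needs chemoselectivity for the terminal olefin and for cross-coupling over β-hydride elimination: the first is secured by using 9-BBN in slight deficit to 3 and adding 9 only after hydroboration is complete, so that no B–H bond meets the Z-olefin or the hydroxyl, the second by the bulky, electron-rich PCy3. The olefin of 9 lies three bonds from the palladium-bearing carbon, so insertion would need a 4-exo closure and is not expected, and the mild hydrated phosphate base should leave the free secondary alcohol and the benzyl ethers untouched.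

Step 5
Reactants: 11 (3S,9Z)-17-[3,5-bis(benzyloxy)phenyl]heptadec-9-en-3-ol
Product: 12 hansfordiol G, 5-[(8Z,15S)-15-hydroxyheptadec-8-en-1-yl]benzene-1,3-diol
Conditions: BCl3 (1 M in CH2Cl2, 5 equiv), C6HMe5 (6 equiv), CH2Cl2, −78 °C; CHCl3/MeOH quench at −78 °C, then aqueous work-up
Reagents that add atoms: none
Why: Lewis-acid cleavage of aryl benzyl ethers by BCl3, with pentamethylbenzene capturing the benzyl cations by Friedel–Crafts alkylation before they can attack the electron-rich resorcinol ring, runs at −78 °C, where the isolated Z-olefin should not be protonated and the carbinol is held as a borate that is hydrolysed on work-up, so the (S)-centre is not touched.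

**Compound list**

1 | 3,5-bis(benzyloxy)benzyl bromide | BrCc1cc(OCc2ccccc2)cc(OCc2ccccc2)c1 | starting material
2 | allylmagnesium bromide | C=CC[Mg]Br | starting material
3 | 1,3-bis(benzyloxy)-5-(but-3-en-1-yl)benzene | C=CCCc1cc(OCc2ccccc2)cc(OCc2ccccc2)c1 | intermediate
4 | 6-bromohex-1-ene | C=CCCCCBr | starting material
5 | (S)-1,2-epoxybutane, (2S)-2-ethyloxirane | CC[C@H]1CO1 | starting material
6 | hex-5-enylmagnesium bromide | C=CCCCC[Mg]Br | intermediate
7 | (S)-dec-9-en-3-ol | CC[C@H](O)CCCCCC=C | intermediate
8 | 5-bromopent-1-ene | C=CCCCBr | starting material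
9 | (3S,9Z)-13-bromotridec-9-en-3-ol | CC[C@H](O)CCCCC/C=C\CCCBr | intermediate
10 | 9-{4-[3,5-bis(benzyloxy)phenyl]butyl}-9-borabicyclo[3.3.1]nonane | B1(CCCCc2cc(OCc3ccccc3)cc(OCc3ccccc3)c2)C2CCCC1CCC2 | intermediate
11 | (3S,9Z)-17-[3,5-bis(benzyloxy)phenyl]heptadec-9-en-3-ol | CC[C@H](O)CCCCC/C=C\CCCCCCCc1cc(OCc2ccccc2)cc(OCc2ccccc2)c1 | intermediate
12 | hansfordiol G, 5-[(8Z,15S)-15-hydroxyheptadec-8-en-1-yl]benzene-1,3-diol | CC[C@H](O)CCCCC/C=C\CCCCCCCc1cc(O)cc(O)c1 | target

Total step count: 5. Longest linear sequence: 4 steps (steps 2, 3, 4, 5).

**Steps most likely to fail**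

Step 3. The cross-metathesis may lose Z-selectivity through secondary metathesis, or divert 7 into homodimer, so that the E-isomer contaminates 9. The fallback builds the olefin by a Wittig reaction; it sets out from 7 and comes back to the route at 9. Ozonolysis of 7 (O3, CH2Cl2/MeOH, −78 °C; PPh3) should give (S)-7-hydroxynonanal F1. The ylide (but-3-en-1-ylidene)triphenylphosphorane F2 is generated from commercial (but-3-en-1-yl)triphenylphosphonium bromide with NaHMDS in THF and used in excess because of the free hydroxyl. At −78 °C it should convert F1 in a salt-free, Z-selective Wittig reaction into (3S,9Z)-trideca-9,12-dien-3-ol F3. 9-BBN (2.1 equiv, one equivalent being taken up by the hydroxyl) should add only to the terminal olefin and give the O,C-bis(9-BBN) intermediate F4. NaOH/H2O2 should oxidise this to (4Z,11S)-tridec-4-ene-1,11-diol F5. Appel bromination with a small excess of CBr4/PPh3 at −20 °C, selective for the primary hydroxyl, should then give 9.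

Step 4. β-Hydride elimination or protodehalogenation of the alkylpalladium intermediate may outrun a transmetalation slowed by the free hydroxyl, and palladium hydride may move the Z-olefin. The fallback joins the same two carbons by a copper-catalysed Grignard–alkyl bromide coupling; it sets out from 3 (and uses 9) and comes back at 11. Borane 10, made from 3 as in step 4, is oxidised (NaOH, H2O2) to 4-[3,5-bis(benzyloxy)phenyl]butan-1-ol F6. Appel bromination (CBr4, PPh3, CH2Cl2, 0 °C) should give 1,3-bis(benzyloxy)-5-(4-bromobutyl)benzene F7, and magnesium in THF {4-[3,5-bis(benzyloxy)phenyl]butyl}magnesium bromide F8. Bromide 9 is first deprotonated with MeMgCl (1.0 equiv, THF, 0 °C) to the chloromagnesium alkoxide of 9 F9. It is then coupled with F8 (Li2CuCl4 3 mol%, THF/NMP, 0 °C); NH4Cl work-up should return 11.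

Step 5. The HCl/BCl3 medium may cause migration or hydrochlorination of the Z-olefin, the resorcinol ring may be C-benzylated if cation capture is incomplete, and the carbinol may be substituted if the mixture warms. The fallback replaces Lewis-acid cleavage by dissolving-metal reduction and leads from 11 directly to 12 (no further compound, F0): Li, NH3(l)/THF, −78 °C, then solid NH4Cl. The benzylic C–O bonds should break through the arene radical anions, an isolated olefin is not reduced without an added alcohol, and the resorcinol ring is protected as its bis-phenoxide.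

**Further compounds**

F1 | step 3 | (S)-7-hydroxynonanal | CC[C@H](O)CCCCCC=O
F2 | step 3 | (but-3-en-1-ylidene)triphenylphosphorane | C=CCC=P(c1ccccc1)(c1ccccc1)c1ccccc1
F3 | step 3 | (3S,9Z)-trideca-9,12-dien-3-ol | CC[C@H](O)CCCCC/C=C\CC=C
F4 | step 3 | O,C-bis(9-BBN) intermediate, 9-{[(3S,9Z)-13-(9-borabicyclo[3.3.1]nonan-9-yl)tridec-9-en-3-yl]oxy}-9-borabicyclo[3.3.1]nonane | CC[C@H](OB1C2CCCC1CCC2)CCCCC/C=C\CCCB1C2CCCC1CCC2
F5 | step 3 | (4Z,11S)-tridec-4-ene-1,11-diol | CC[C@H](O)CCCCC/C=C\CCCO
F6 | step 4 | 4-[3,5-bis(benzyloxy)phenyl]butan-1-ol | OCCCCc1cc(OCc2ccccc2)cc(OCc2ccccc2)c1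
F7 | step 4 | 1,3-bis(benzyloxy)-5-(4-bromobutyl)benzene | BrCCCCc1cc(OCc2ccccc2)cc(OCc2ccccc2)c1
F8 | step 4 | {4-[3,5-bis(benzyloxy)phenyl]butyl}magnesium bromide | Br[Mg]CCCCc1cc(OCc2ccccc2)cc(OCc2ccccc2)c1
F9 | step 4 | chloromagnesium alkoxide of 9 | CC[C@H](O[Mg]Cl)CCCCC/C=C\CCCBr
F0 | step 5 | none | none
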